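The route rests on two chromene disconnections. The acetyl-bearing chromene (ring A) is closed last, by condensing a single-enantiomer α-branched aldehyde with 2,4-dihydroxy-6-methoxyacetophenone. The pyran of the dimethoxychromene (ring B; O1–C2–C3=C4–C4a–C8a) is not closed at six members: an aryne spanning C4a/C8a adds across the C=O of 3-methylbut-2-enal to give a four-membered 2H-benzoxete (O1, C4, C4a, C8a), which expands by C3 and C2 through 4π opening and oxa-6π closure, all in one operation. The step exploits the C5 methoxy group beside C4a (C8 bears H), which fixes where oxygen adds. The precursor is an ortho-silylaryl triflate with no pyran ring. The stereocentre comes from a copper-catalysed asymmetric methyl conjugate addition.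

Key step: step 4

Assumption: the stabilised ylide S-ethyl 2-(triphenyl-λ5-phosphanylidene)ethanethioate is taken as purchasable (otherwise two routine operations from bromoacetyl bromide, ethanethiol and triphenylphosphine).

Step 1
Reactants: 1 4-hydroxy-2,6-dimethoxybenzaldehyde
Product: 2 3-bromo-4-hydroxy-2,6-dimethoxybenzaldehyde
Conditions: NBS (1.05 equiv), MeCN, 0 °C
Reagents that add atoms: N-bromosuccinimide O=C1CCC(=O)N1Br
Why: Electrophilic aromatic bromination, in which the two equivalent positions ortho to the phenol are also ortho and para to a methoxy group while the formyl group tempers the ring against a second bromination, so one bromine should enter beside OH.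

Step 2
Reactants: 2 3-bromo-4-hydroxy-2,6-dimethoxybenzaldehyde
Product: 3 2-bromo-4-(dimethoxymethyl)-3,5-dimethoxyphenol
Conditions: HC(OMe)3, MeOH, TsOH (cat.), 25 °C; then Et3N
Reagents that add atoms: trimethyl orthoformate COC(OC)OC
Why: Acid-catalysed acetalisation driven by the orthoformate, needed because a free aldehyde would not survive butyllithium in step 3 and would compete for the aryne in step 4.

Step 3
Reactants: 3 2-bromo-4-(dimethoxymethyl)-3,5-dimethoxyphenol
Product: 6 4-(dimethoxymethyl)-3,5-dimethoxy-2-(trimethylsilyl)phenyl trifluoromethanesulfonate, via aryl trimethylsilyl ether 4 (not isolated), via lithium 2-silylphenolate 5 (not isolated)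
Conditions: HMDS, THF, 65 °C; evaporate; nBuLi, THF, −100 °C; Tf2O, −100 → −78 °C
Reagents that add atoms: hexamethyldisilazane C[Si](C)(C)N[Si](C)(C)C; trifluoromethanesulfonic anhydride O=S(=O)(OS(=O)(=O)C(F)(F)F)C(F)(F)F
Why: O-silylation, bromine–lithium exchange, anionic 1,3-O→C silyl shift (retro-Brook rearrangement) and O-triflation of the resulting phenolate are the standard sequence to ortho-silylaryl triflates, and the acetal and methoxy groups are inert to nBuLi at −100 °C.

Step 4
Reactants: 6 4-(dimethoxymethyl)-3,5-dimethoxy-2-(trimethylsilyl)phenyl trifluoromethanesulfonate; 7 3-methylbut-2-enal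
Product: 12 5,7-dimethoxy-2,2-dimethyl-2H-chromene-6-carbaldehyde, via aryne 8 (not isolated), via 2H-benzoxete 9 (not isolated), via ortho-quinone methide 10 (not isolated), via chromene dimethyl acetal 11 (not isolated)
Conditions: CsF (3 equiv), 7 (3 equiv), MeCN, 25 °C; then aq. citric acid, THF, 25 °C
Reagents that add atoms: 3-methylbut-2-enal (7) CC(C)=CC=O; water O
Why: Fluoride removes the silyl group with loss of triflate to give aryne 8, whose triple bond joins the future C4a (flanked by OMe at C5) and C8a (flanked by H at C8). The carbonyl oxygen of 7 adds to C8a, the aryne carbon remote from methoxy, because the aryl anion then develops at C4a beside the inductively withdrawing OMe, and C4a closes on the carbonyl carbon in a stepwise [2+2] (four-membered closure by C–C bond formation) to give 2H-benzoxete 9. Ring strain then drives a thermal 4π electrocyclic opening of 9 (O1–C4 cleavage) to ortho-quinone methide 10, and a 6π oxa-electrocyclisation forms O1–C2, so the four-membered O1–C4–C4a–C8a ring has grown by C3 and C2 into the pyran. The closest known reaction type is the fluoride-mediated reaction of arynes with α,β-unsaturated aldehydes to give 2H-chromenes, related to aryne insertion into the C=O bond of formamides. No stereocentre is formed; the step needs regioselectivity at the aryne, secured by the C5 methoxy group, and addition at C=O in preference to [4+2] or ene reactions, favoured by the nucleophilic carbonyl oxygen, the excess of 7 and the masking of the aryl aldehyde as its acetal. The citric acid work-up then hydrolyses acetal 11 to aldehyde 12 without protonating the chromene.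

Step 5
Reactants: 12 5,7-dimethoxy-2,2-dimethyl-2H-chromene-6-carbaldehyde; 13 S-ethyl 2-(triphenyl-λ5-phosphanylidene)ethanethioate
Product: 14 S-ethyl (2E)-3-(5,7-dimethoxy-2,2-dimethyl-2H-chromen-6-yl)prop-2-enethioate
Conditions: 13 (1.3 equiv), toluene, 90 °C
Reagents that add atoms: S-ethyl 2-(triphenyl-λ5-phosphanylidene)ethanethioate (13) CCSC(=O)C=P(c1ccccc1)(c1ccccc1)c1ccccc1
Why: Wittig olefination with a stabilised ylide, which should give the (E)-enethioate under thermodynamic control even with the two flanking methoxy groups.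

Step 6
Reactants: 14 S-ethyl (2E)-3-(5,7-dimethoxy-2,2-dimethyl-2H-chromen-6-yl)prop-2-enethioate
Product: 15 S-ethyl (3S)-3-(5,7-dimethoxy-2,2-dimethyl-2H-chromen-6-yl)butanethioate
Conditions: MeMgBr, CuI (3 mol%), Tol-BINAP (3.3 mol%, enantiomer selected for Si-face attack), tBuOMe, −70 °C
Reagents that add atoms: methylmagnesium bromide C[Mg]Br
Why: Copper-catalysed asymmetric conjugate addition of a Grignard reagent to an α,β-unsaturated thioester, in which the chiral bisphosphine–copper complex delivers CH3 to one face of the enethioate; the ligand enantiomer (both are sold) is chosen for Si-face attack at C3, which sets the (3S) centre, and the thioester supplies the electrophilicity that MeMgBr needs at −70 °C.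

Step 7
Reactants: 15 S-ethyl (3S)-3-(5,7-dimethoxy-2,2-dimethyl-2H-chromen-6-yl)butanethioate; 16 2,2-dimethoxypropane
Product: 18 S-ethyl 2-[(1S)-1-(5,7-dimethoxy-2,2-dimethyl-2H-chromen-6-yl)ethyl]-3-methoxy-3-methylbutanethioate (both C2 epimers), via silyl ketene thioacetal 17 (not isolated)
Conditions: LiN(iPr)2, Me3SiCl, THF, −78 °C; solvent exchange; 16, Me3SiOTf (10 mol%), CH2Cl2, −78 °C
Reagents that add atoms: 2,2-dimethoxypropane (16) COC(C)(C)OC
Why: Deprotonation and O-silylation give silyl ketene thioacetal 17, whose Mukaiyama aldol-type addition to the oxocarbenium ion from ketal 16 installs the C(CH3)2OMe unit; the new C2 centre forms without control, which is harmless because it becomes sp2 in step 9, and the benzylic centre (β to the carbonyl) is not touched.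

Step 8
Reactants: 18 S-ethyl 2-[(1S)-1-(5,7-dimethoxy-2,2-dimethyl-2H-chromen-6-yl)ethyl]-3-methoxy-3-methylbutanethioate
Product: 19 2-[(1S)-1-(5,7-dimethoxy-2,2-dimethyl-2H-chromen-6-yl)ethyl]-3-methoxy-3-methylbutanal (both C2 epimers)
Conditions: iBu2AlH, CH2Cl2, −78 °C; aq. potassium sodium tartrate
Reagents that add atoms: none
Why: Partial reduction of a thioester by iBu2AlH, which should stop at the hemithioacetal aluminate at −78 °C and release the aldehyde on work-up.

Step 9
Reactants: 19 2-[(1S)-1-(5,7-dimethoxy-2,2-dimethyl-2H-chromen-6-yl)ethyl]-3-methoxy-3-methylbutanal; 20 1-(2,4-dihydroxy-6-methoxyphenyl)ethan-1-one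
Product: 23 1-{3-[(1S)-1-(5,7-dimethoxy-2,2-dimethyl-2H-chromen-6-yl)ethyl]-5-hydroxy-7-methoxy-2,2-dimethyl-2H-chromen-6-yl}ethan-1-one (target), via enal 21 (not isolated), via ortho-quinone methide 22 (not isolated)
Conditions: 20 (1.5 equiv), ethylenediammonium diacetate (20 mol%), toluene, 110 °C
Reagents that add atoms: 1-(2,4-dihydroxy-6-methoxyphenyl)ethan-1-one (20) CC(=O)c1c(O)cc(O)cc1OC
Why: Amine/acid-catalysed phenol–enal chromenylation (Knoevenagel-type C-alkylation, then oxa-6π electrocyclisation), in which the catalyst eliminates methanol from 19 by way of its enamine to give enal 21 as the iminium ion, the ring carbon of 20 between the two hydroxyls adds, loss of the amine gives quinone methide 22 and closure by the non-chelated 4-OH forms ring A, the stereocentre staying outside the reacting π system.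

Compound list
1 | 4-hydroxy-2,6-dimethoxybenzaldehyde | COc1cc(O)cc(OC)c1C=O | starting material
2 | 3-bromo-4-hydroxy-2,6-dimethoxybenzaldehyde | COc1cc(O)c(Br)c(OC)c1C=O | intermediate
3 | 2-bromo-4-(dimethoxymethyl)-3,5-dimethoxyphenol | COc1cc(O)c(Br)c(OC)c1C(OC)OC | intermediate
4 | [2-bromo-4-(dimethoxymethyl)-3,5-dimethoxyphenoxy]trimethylsilane | COc1cc(O[Si](C)(C)C)c(Br)c(OC)c1C(OC)OC | intermediate
5 | lithium 4-(dimethoxymethyl)-3,5-dimethoxy-2-(trimethylsilyl)phenolate | COc1cc([O-])c([Si](C)(C)C)c(OC)c1C(OC)OC.[Li+] | intermediate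
6 | 4-(dimethoxymethyl)-3,5-dimethoxy-2-(trimethylsilyl)phenyl trifluoromethanesulfonate | COc1cc(OS(=O)(=O)C(F)(F)F)c([Si](C)(C)C)c(OC)c1C(OC)OC | intermediate
7 | 3-methylbut-2-enal | CC(C)=CC=O | starting material
8 | 4-(dimethoxymethyl)-3,5-dimethoxy-1,2-didehydrobenzene (aryne) | COC1=C(C(OC)OC)C(OC)=CC#C1 | intermediate
9 | 4-(dimethoxymethyl)-3,5-dimethoxy-2-(2-methylprop-1-en-1-yl)-2H-1-benzoxete | COc1c(C(OC)OC)c(OC)cc2c1C(C=C(C)C)O2 | intermediate
10 | 4-(dimethoxymethyl)-3,5-dimethoxy-6-(3-methylbut-2-en-1-ylidene)cyclohexa-2,4-dien-1-one (alkene geometry not defined) | O=C1C=C(OC)C(C(OC)OC)=C(OC)C1=CC=C(C)C | intermediate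
11 | 6-(dimethoxymethyl)-5,7-dimethoxy-2,2-dimethyl-2H-chromene | COC(OC)c1c(OC)cc2OC(C)(C)C=Cc2c1OC | intermediate
12 | 5,7-dimethoxy-2,2-dimethyl-2H-chromene-6-carbaldehyde | O=Cc1c(OC)cc2OC(C)(C)C=Cc2c1OC | intermediate
13 | S-ethyl 2-(triphenyl-λ5-phosphanylidene)ethanethioate | CCSC(=O)C=P(c1ccccc1)(c1ccccc1)c1ccccc1 | starting material
14 | S-ethyl (2E)-3-(5,7-dimethoxy-2,2-dimethyl-2H-chromen-6-yl)prop-2-enethioate | CCSC(=O)/C=C/c1c(OC)cc2OC(C)(C)C=Cc2c1OC | intermediate
15 | S-ethyl (3S)-3-(5,7-dimethoxy-2,2-dimethyl-2H-chromen-6-yl)butanethioate | CCSC(=O)C[C@H](C)c1c(OC)cc2OC(C)(C)C=Cc2c1OC | intermediate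
16 | 2,2-dimethoxypropane | COC(C)(C)OC | starting material
17 | {[(3S)-3-(5,7-dimethoxy-2,2-dimethyl-2H-chromen-6-yl)-1-(ethylsulfanyl)but-1-en-1-yl]oxy}trimethylsilane (E/Z mixture) | CCSC(O[Si](C)(C)C)=C[C@H](C)c1c(OC)cc2OC(C)(C)C=Cc2c1OC | intermediate
18 | S-ethyl 2-[(1S)-1-(5,7-dimethoxy-2,2-dimethyl-2H-chromen-6-yl)ethyl]-3-methoxy-3-methylbutanethioate (both C2 epimers) | CCSC(=O)C(C(C)(C)OC)[C@H](C)c1c(OC)cc2OC(C)(C)C=Cc2c1OC | intermediate
19 | 2-[(1S)-1-(5,7-dimethoxy-2,2-dimethyl-2H-chromen-6-yl)ethyl]-3-methoxy-3-methylbutanal (both C2 epimers) | O=CC(C(C)(C)OC)[C@H](C)c1c(OC)cc2OC(C)(C)C=Cc2c1OC | intermediate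
20 | 1-(2,4-dihydroxy-6-methoxyphenyl)ethan-1-one | CC(=O)c1c(O)cc(O)cc1OC | starting material
21 | 2-[(1R)-1-(5,7-dimethoxy-2,2-dimethyl-2H-chromen-6-yl)ethyl]-3-methylbut-2-enal (same spatial arrangement as in 19; the descriptor changes only because the enal carbon now outranks the aryl group) | CC(C)=C(C=O)[C@H](C)c1c(OC)cc2OC(C)(C)C=Cc2c1OC | intermediate
22 | 4-acetyl-6-{2-[(1S)-1-(5,7-dimethoxy-2,2-dimethyl-2H-chromen-6-yl)ethyl]-3-methylbut-2-en-1-ylidene}-5-hydroxy-3-methoxycyclohexa-2,4-dien-1-one (exocyclic alkene geometry not defined) | CC(=O)C1=C(O)C(=CC(=C(C)C)[C@H](C)c2c(OC)cc3OC(C)(C)C=Cc3c2OC)C(=O)C=C1OC | intermediate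
23 | 1-{3-[(1S)-1-(5,7-dimethoxy-2,2-dimethyl-2H-chromen-6-yl)ethyl]-5-hydroxy-7-methoxy-2,2-dimethyl-2H-chromen-6-yl}ethan-1-one | COc1cc2c(c(O)c1C(C)=O)C=C([C@H](C)c1c(OC)cc3c(c1OC)C=CC(C)(C)O3)C(C)(C)O2 | target

Total step count: 9. Longest linear sequence: 9 steps (1 to 23); compounds 7, 13, 16 and 20 are bought.

Steps most likely to fail

Step 4. The aryne may be consumed by self-addition, by [4+2] addition across the enal or by an ene reaction before the carbonyl oxygen intercepts it. The fallback sets out from 1 and comes back at 12. Compound 1 is O-alkylated with 3-chloro-3-methylbut-1-yne (K2CO3, KI, CuCl cat., acetone, 56 °C) to 4-[(2-methylbut-3-yn-2-yl)oxy]-2,6-dimethoxybenzaldehyde F1. Heating this ether in N,N-diethylaniline at 190 °C (propargyl Claisen rearrangement, 1,5-hydrogen shift, oxa-6π closure; the two ortho positions are equivalent) should give 12 directly.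

Step 9. Carbon–carbon bond formation at the crowded, fully substituted iminium ion may be slow, and alkylation may stray to the ring carbon between OH and OMe. The fallback sets out from 19 and comes back at 23. Compound 19 is condensed under the same amine catalysis with 1-(2,4,6-trihydroxyphenyl)ethan-1-one, which is more nucleophilic and offers only one kind of ring carbon, to give 1-{3-[(1S)-1-(5,7-dimethoxy-2,2-dimethyl-2H-chromen-6-yl)ethyl]-5,7-dihydroxy-2,2-dimethyl-2H-chromen-6-yl}ethan-1-one F2. Mono-O-methylation (MeI, 1 equiv, K2CO3, acetone) should then take the less hindered 7-OH, the 5-OH being held in a hydrogen bond to the acetyl group and shielded by the peri C4–H, to give 23.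

Step 6. Methyl transfer may be slow or poorly face-selective, because the styryl acceptor is twisted by two ortho methoxy groups and deactivated by the electron-rich ring. The fallback sets out from 12 and comes back at 15, replacing catalyst control by a covalently bound auxiliary. Knoevenagel–Doebner condensation of 12 with malonic acid (pyridine, piperidine, 90 °C) gives (2E)-3-(5,7-dimethoxy-2,2-dimethyl-2H-chromen-6-yl)prop-2-enoic acid F3. Its pivaloyl mixed anhydride (PivCl, Et3N) acylates lithiated (4S)-4-phenyl-1,3-oxazolidin-2-one to (4S)-3-[(2E)-3-(5,7-dimethoxy-2,2-dimethyl-2H-chromen-6-yl)prop-2-enoyl]-4-phenyl-1,3-oxazolidin-2-one F4. MeMgBr with CuBr·SMe2 (THF, −40 °C) should add methyl to the magnesium-chelated s-cis imide from the face opposite the phenyl group, giving (4S)-3-[(3S)-3-(5,7-dimethoxy-2,2-dimethyl-2H-chromen-6-yl)butanoyl]-4-phenyl-1,3-oxazolidin-2-one F5, from which any minor diastereomer can be removed by chromatography or crystallisation. EtSLi (THF, 0 °C) then cleaves the auxiliary and returns thioester 15.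

Further compounds
F1 | step 4 | 4-[(2-methylbut-3-yn-2-yl)oxy]-2,6-dimethoxybenzaldehyde | COc1cc(OC(C)(C)C#C)cc(OC)c1C=O
F2 | step 9 | 1-{3-[(1S)-1-(5,7-dimethoxy-2,2-dimethyl-2H-chromen-6-yl)ethyl]-5,7-dihydroxy-2,2-dimethyl-2H-chromen-6-yl}ethan-1-one | CC(=O)c1c(O)cc2c(c1O)C=C([C@H](C)c1c(OC)cc3c(c1OC)C=CC(C)(C)O3)C(C)(C)O2
F3 | step 6 | (2E)-3-(5,7-dimethoxy-2,2-dimethyl-2H-chromen-6-yl)prop-2-enoic acid | OC(=O)/C=C/c1c(OC)cc2OC(C)(C)C=Cc2c1OC
F4 | step 6 | (4S)-3-[(2E)-3-(5,7-dimethoxy-2,2-dimethyl-2H-chromen-6-yl)prop-2-enoyl]-4-phenyl-1,3-oxazolidin-2-one | O=C1OC[C@H](c2ccccc2)N1C(=O)/C=C/c1c(OC)cc2OC(C)(C)C=Cc2c1OC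
F5 | step 6 | (4S)-3-[(3S)-3-(5,7-dimethoxy-2,2-dimethyl-2H-chromen-6-yl)butanoyl]-4-phenyl-1,3-oxazolidin-2-one | O=C1OC[C@H](c2ccccc2)N1C(=O)C[C@H](C)c1c(OC)cc2OC(C)(C)C=Cc2c1OC
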